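**Plan**

- Retrosynthesis: C6=O and C7=C7a of the target are unmasked from a 6,7a-bis(silyloxy)cyclohexa-1,4-diene. C3a–C7a and C4–C5 are then cut together (retro-[4+2]), then the C7a–O1 ester bond, and last the carbinol–CHMe bond (C2–C3) of the homopropargylic alcohol.
- Enabling feature: ring A (C3a–C4–C5–C6–C7–C7a) carries oxygen on C5, C6 and C7a and shares the C3a–C7a bond with dihydrofuran ring B. C5 and C7a are 1,4 to each other, so a C7a=C7–C6=C5 diene hung through O1–C2–C3 from a C3a≡C4 alkyne already holds every atom of both rings.
- Forward: alcohol 5 (C2, C3, alkyne) and acyl Meldrum's acid 11 (C5–C7a with allyl and methoxy) are joined as β-keto ester 13. Two silylations give diene 16, rings A and B close in one step, and loss of silanol gives 18.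
- Stereochemistry: C3 comes from (R)-but-3-yn-2-ol by chirality transfer through an allenylzinc, and C2 from the anti-selective addition to the aldehyde. C5 comes from the diene face chosen by C2/C3 together with the fixed diene geometry; the auxiliary C7a centre is erased at the end.

Key step: step 9

Remark: locants C2–C7a are those of the benzofuranone core of 18. The centre made in step 3 is racemic, so 13 and 14 are epimer mixtures at the future C5; this is harmless because step 8 makes that carbon planar and step 9 recreates it.

**Step 1**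
Reactants: 1 (R)-but-3-yn-2-ol
Product: 2 (R)-but-3-yn-2-yl methanesulfonate
Conditions: MsCl, Et3N, CH2Cl2, −78 °C
Reagents that add atoms: methanesulfonyl chloride, CS(=O)(=O)Cl
Why: O-sulfonylation (mesylation) of a secondary propargylic alcohol leaves the C–O bond untouched, so the R centre is retained.

**Step 2**
Reactants: 2 (R)-but-3-yn-2-yl methanesulfonate; 3 3,4,5-trimethoxybenzaldehyde
Product: 5 (1S,2S)-2-methyl-1-(3,4,5-trimethoxyphenyl)but-3-yn-1-ol, via allenylzinc mesylate 4 (not isolated)
Conditions: Pd(OAc)2 (5 mol %), PPh3 (5 mol %), ZnEt2 (3 equiv), THF, −78 → −20 °C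
Reagents that add atoms: none
Why: Palladium-catalysed, zinc-mediated propargylation (Marshall propargylation): zerovalent palladium formed in situ displaces the mesylate in an anti SN2′ sense, ZnEt2 transmetalates to the (P)-allenylzinc 4, and its cyclic SE2′ addition to 3 with the aryl group turned away from the allenyl methyl transfers the axial chirality to the methyl-bearing carbon (future C3, S) and sets the carbinol carbon (future C2, S) as the anti diastereomer.

**Step 3**
Reactants: 6 methyl methoxyacetate
Product: 8 methyl 2-methoxypent-4-enoate (racemic), via lithium enolate 7 (not isolated)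
Conditions: LiN(i-Pr)2, THF, −78 °C; allyl bromide, DMPU, −78 → −20 °C
Reagents that add atoms: allyl bromide, C=CCBr
Why: Enolate alkylation of the chelated lithium enolate of an α-alkoxy ester with a reactive allylic bromide; the new centre is racemic and is planarised later.

**Step 4**
Reactants: 8 methyl 2-methoxypent-4-enoate
Product: 9 2-methoxypent-4-enoic acid (racemic)
Conditions: LiOH·H2O, THF–H2O, 0 °C → rt; then 1 M HCl
Reagents that add atoms: lithium hydroxide, [Li+].[OH-]
Why: Ester saponification under mild LiOH conditions leaves the ether and the terminal alkene untouched.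

**Step 5**
Reactants: 9 2-methoxypent-4-enoic acid; 10 Meldrum's acid
Product: 11 5-(1-hydroxy-2-methoxypent-4-en-1-ylidene)-2,2-dimethyl-1,3-dioxane-4,6-dione
Conditions: DCC, DMAP, CH2Cl2, 0 °C → rt
Reagents that add atoms: none
Why: Carbodiimide-mediated C-acylation of Meldrum's acid gives the enolised acyl Meldrum's acid, a storable acylketene precursor.

**Step 6**
Reactants: 11 5-(1-hydroxy-2-methoxypent-4-en-1-ylidene)-2,2-dimethyl-1,3-dioxane-4,6-dione; 5 (1S,2S)-2-methyl-1-(3,4,5-trimethoxyphenyl)but-3-yn-1-ol
Product: 13 (1S,2S)-2-methyl-1-(3,4,5-trimethoxyphenyl)but-3-yn-1-yl 4-methoxy-3-oxohept-6-enoate, via acylketene 12 (not isolated)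
Conditions: toluene, 90 °C
Reagents that add atoms: none
Why: Thermal fragmentation of the acyl Meldrum's acid (loss of acetone and CO2) releases acylketene 12, which the secondary alcohol traps in a base-free acylation that touches neither the two stereocentres of 5 nor the alkyne.

**Step 7**
Reactants: 13 (1S,2S)-2-methyl-1-(3,4,5-trimethoxyphenyl)but-3-yn-1-yl 4-methoxy-3-oxohept-6-enoate
Product: 14 (1S,2S)-2-methyl-1-(3,4,5-trimethoxyphenyl)but-3-yn-1-yl (2E)-4-methoxy-3-(trimethylsilyloxy)hepta-2,6-dienoate
Conditions: Me3SiCl, Et3N, toluene, rt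
Reagents that add atoms: chlorotrimethylsilane, C[Si](C)(C)Cl
Why: Amine-mediated silyl enol ether formation from the enolised β-keto ester gives the conjugated 3-silyloxy enoate (expected mainly 2E; this bond becomes the central single bond of the diene) and masks O6 so that it cannot chelate lithium in step 8.

**Step 8**
Reactants: 14 (1S,2S)-2-methyl-1-(3,4,5-trimethoxyphenyl)but-3-yn-1-yl (2E)-4-methoxy-3-(trimethylsilyloxy)hepta-2,6-dienoate
Product: 16 (1S,2S)-2-methyl-1-(3,4,5-trimethoxyphenyl)but-3-yn-1-yl (1Z,3E)-4-methoxy-1,3-bis(trimethylsilyloxy)hepta-1,3,6-trien-1-yl ether, via lithium dienolate 15 (not isolated)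
Conditions: LiN(i-Pr)2 (1.1 equiv), THF, −78 °C; Me3SiCl, −78 °C → rt; used crude
Reagents that add atoms: chlorotrimethylsilane, C[Si](C)(C)Cl
Why: Carbonyl-directed kinetic γ-deprotonation (vinylogous enolisation) followed by O-silylation, the standard route to 1-alkoxy-1,3-bis(silyloxy) dienes: the ester oxygen that guides the amide to H5 becomes the inside O–Li and then OSiMe3 at C7a (1Z), the smaller, dipole-opposed methoxy group takes the inside position at C5 once O6 is silylated (3E), and ester-directed deprotonation at −78 °C is expected to outpace removal of the acetylenic hydrogen.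

**Step 9**
Reactants: 16 (1S,2S)-2-methyl-1-(3,4,5-trimethoxyphenyl)but-3-yn-1-yl (1Z,3E)-4-methoxy-1,3-bis(trimethylsilyloxy)hepta-1,3,6-trien-1-yl ether
Product: 17 (2S,3S,5R,7aR)-5-methoxy-3-methyl-5-(prop-2-en-1-yl)-2-(3,4,5-trimethoxyphenyl)-6,7a-bis(trimethylsilyloxy)-2,3,5,7a-tetrahydro-1-benzofuran
Conditions: toluene (0.02 M, degassed), Et3N (0.1 equiv), sealed tube, 110–140 °C
Reagents that add atoms: none
Why: Proposed new method: a concerted, suprafacial thermal [4+2] cycloaddition (type 1 intramolecular Diels–Alder) is proposed in which the electron-rich C7a=C7–C6=C5 diene adds across the unactivated C3a≡C4 alkyne and forms C3a–C7a and C4–C5 together; an alkyne dienophile raises no endo/exo question and the homopropargylic ketene acetal has no [3,3] escape route. The closest known reactions are thermal intramolecular Diels–Alder reactions of 2-silyloxy dienes and of dienes with tethered unactivated alkynes that give cyclohexa-1,4-dienes, and intermolecular cycloadditions of 1-alkoxy-1,3-bis(silyloxy) dienes; a ketene-acetal oxygen as tether atom and a diene substituted at all four terminal positions have not been combined with them. Ring A closes as the six-membered cycloadduct ring (four diene carbons plus the two alkyne carbons), and ring B closes through the same C3a–C7a bond as the five-membered tether ring O1–C2–C3–C3a–C7a, which gives the fused bicycle. C7a is set by the choice of diene face: the forming ring B is an envelope with C2 as the flap, tipped so that O1 stays conjugated, and only addition to one face lets the trans aryl (C2) and methyl (C3) groups both sit pseudo-equatorial, which puts the inside OSiMe3 on the side of the C3 methyl (7aR). C5 follows from C7a by suprafacial addition to the (3E) terminus, so that the inside methoxy ends cis to the C7a silyloxy group and the outside allyl cis to O1 (5R). The step needs diene-face selectivity and a rate sufficient below the temperature of Cope allyl shifts; the substituted tether is meant to secure the first, and the five-membered tether with small, oxygen-only inside groups the second.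

**Step 10**
Reactants: 17 (2S,3S,5R,7aR)-5-methoxy-3-methyl-5-(prop-2-en-1-yl)-2-(3,4,5-trimethoxyphenyl)-6,7a-bis(trimethylsilyloxy)-2,3,5,7a-tetrahydro-1-benzofuran
Product: 18 (2S,3S,5R)-5-methoxy-3-methyl-5-(prop-2-en-1-yl)-2-(3,4,5-trimethoxyphenyl)-2,3-dihydro-1-benzofuran-6(5H)-one
Conditions: 0.1 M HCl, THF–H2O, 0 °C
Reagents that add atoms: none
Why: Silyl enol ether hydrolysis coupled with β-elimination of silanol: cleavage of the C6 silyl enol ether and ionisation of the C7a silyl ketal through the O1-stabilised oxocarbenium ion give the cross-conjugated vinylogous ester, while C2, C3 and quaternary C5 are not involved and C7a becomes sp2.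

**Compound list**

1 | (R)-but-3-yn-2-ol | C#C[C@@H](C)O | starting material
2 | (R)-but-3-yn-2-yl methanesulfonate | C#C[C@@H](C)OS(C)(=O)=O | intermediate
3 | 3,4,5-trimethoxybenzaldehyde | COc1cc(C=O)cc(OC)c1OC | starting material
4 | (P)-buta-1,2-dien-1-ylzinc methanesulfonate, aS allene (not isolated) | [H]C(C)=[C@]=C([H])[Zn]OS(C)(=O)=O | intermediate
5 | (1S,2S)-2-methyl-1-(3,4,5-trimethoxyphenyl)but-3-yn-1-ol | O[C@H](c1cc(OC)c(OC)c(OC)c1)[C@@H](C)C#C | intermediate
6 | methyl methoxyacetate | COCC(=O)OC | starting material
7 | lithium 1,2-dimethoxyethen-1-olate, chelated enolate of 6 (not isolated) | CO/C=C(\O[Li])OC | intermediate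
8 | methyl 2-methoxypent-4-enoate (racemic) | C=CCC(OC)C(=O)OC | intermediate
9 | 2-methoxypent-4-enoic acid (racemic) | C=CCC(OC)C(=O)O | intermediate
10 | Meldrum's acid (2,2-dimethyl-1,3-dioxane-4,6-dione) | CC1(C)OC(=O)CC(=O)O1 | starting material
11 | 5-(1-hydroxy-2-methoxypent-4-en-1-ylidene)-2,2-dimethyl-1,3-dioxane-4,6-dione | C=CCC(OC)C(O)=C1C(=O)OC(C)(C)OC1=O | intermediate
12 | 4-methoxyhepta-1,6-diene-1,3-dione, acylketene (not isolated) | C=CCC(OC)C(=O)C=C=O | intermediate
13 | (1S,2S)-2-methyl-1-(3,4,5-trimethoxyphenyl)but-3-yn-1-yl 4-methoxy-3-oxohept-6-enoate (epimers at C4 of the acyl chain) | C=CCC(OC)C(=O)CC(=O)O[C@H](c1cc(OC)c(OC)c(OC)c1)[C@@H](C)C#C | intermediate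
14 | (1S,2S)-2-methyl-1-(3,4,5-trimethoxyphenyl)but-3-yn-1-yl (2E)-4-methoxy-3-(trimethylsilyloxy)hepta-2,6-dienoate | C=CCC(OC)/C(O[Si](C)(C)C)=C\C(=O)O[C@H](c1cc(OC)c(OC)c(OC)c1)[C@@H](C)C#C | intermediate
15 | lithium dienolate of 14, O–Li and methoxy inside, same geometry as 16 (not isolated) | C=CC/C(OC)=C(O[Si](C)(C)C)/C=C(\O[Li])O[C@H](c1cc(OC)c(OC)c(OC)c1)[C@@H](C)C#C | intermediate
16 | (1S,2S)-2-methyl-1-(3,4,5-trimethoxyphenyl)but-3-yn-1-yl (1Z,3E)-4-methoxy-1,3-bis(trimethylsilyloxy)hepta-1,3,6-trien-1-yl ether | C=CC/C(OC)=C(O[Si](C)(C)C)/C=C(\O[Si](C)(C)C)O[C@H](c1cc(OC)c(OC)c(OC)c1)[C@@H](C)C#C | intermediate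
17 | (2S,3S,5R,7aR)-5-methoxy-3-methyl-5-(prop-2-en-1-yl)-2-(3,4,5-trimethoxyphenyl)-6,7a-bis(trimethylsilyloxy)-2,3,5,7a-tetrahydro-1-benzofuran | C=CC[C@@]1(OC)C=C2[C@](O[Si](C)(C)C)(C=C1O[Si](C)(C)C)O[C@H](c1cc(OC)c(OC)c(OC)c1)[C@H]2C | intermediate
18 | (2S,3S,5R)-5-methoxy-3-methyl-5-(prop-2-en-1-yl)-2-(3,4,5-trimethoxyphenyl)-2,3-dihydro-1-benzofuran-6(5H)-one | C=CC[C@@]1(OC)C=C2C(=CC1=O)O[C@H](c1cc(OC)c(OC)c(OC)c1)[C@H]2C | target

**Step count**

Total: 10 steps. Longest linear sequence: 8 steps (from 6 through steps 3, 4, 5, 6, 7, 8, 9 and 10); the branch from 1 joins at step 6.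

**Steps most likely to fail**

Step 9 (proposed new method). The cycloaddition may be outrun by thermal silyl migration in the diene or by Cope shift of the allyl group in the adduct, because the alkyne is unactivated. The fallback uses known chemistry and makes the two ring bonds stepwise on a metal instead of in a thermal pericyclic step. Diene 16 would be treated with [RhCl(C8H14)2]2 and P[OCH(CF3)2]3 in THF at 25–55 °C. This is the monovalent-rhodium-catalysed intramolecular [4+2] cycloaddition established for dienes tethered to unactivated terminal alkynes (oxidative cyclisation to a rhodacycle, then reductive elimination). It runs under neutral, aprotic conditions well below the temperatures of silyl and allyl migration, and a chiral diphosphine on rhodium would add a handle on the diene face. The fallback sets out from 16 and comes back to the route at 17; no new compound is made (F0).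

Step 8. The amide base may also remove the acetylenic hydrogen, γ-deprotonation of the hindered methine may be incomplete, and the (1Z,3E) geometry may erode. The fallback gives up the lithium dienolate altogether. β-Keto ester 13 would be bis-silylated in one flask by soft enolisation with Me3SiOTf (2.5 equiv) and Et3N (3 equiv) in Et2O at 0 °C, the silyl triflate/amine route to 1,3-bis(silyloxy) dienes. Each carbonyl is first O-silylated and then deprotonated by the amine, so no base strong enough to metalate the alkyne is present, and the geometry is set under equilibrating conditions and would be checked by NOE before use. The fallback sets out from 13, bypasses 14 and 15, and comes back at 16; no new compound is made (F0).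

Step 2. Anti/syn selectivity may erode with the unbranched aromatic aldehyde, and the allenylzinc may partly racemise before it adds. The fallback builds the same two centres by Brown crotylboration and then converts vinyl into ethynyl. Aldehyde 3 and (−)-B-(E)-crotyldiisopinocampheylborane (from (+)-α-pinene; THF, −78 °C, then NaOH/H2O2) should give, by attack on the Si face through a chair transition state, the anti homoallylic alcohol (1S,2S)-2-methyl-1-(3,4,5-trimethoxyphenyl)but-3-en-1-ol F1. Silylation (TBSCl, imidazole, DMF) would give tert-butyldimethyl{[(1S,2S)-2-methyl-1-(3,4,5-trimethoxyphenyl)but-3-en-1-yl]oxy}silane F2. Ozonolysis (O3, CH2Cl2, −78 °C; PPh3) would give (2R,3S)-3-(tert-butyldimethylsilyloxy)-2-methyl-3-(3,4,5-trimethoxyphenyl)propanal F3. Ohira–Bestmann homologation (dimethyl 1-diazo-2-oxopropylphosphonate, K2CO3, MeOH, 0 °C) would give tert-butyldimethyl{[(1S,2S)-2-methyl-1-(3,4,5-trimethoxyphenyl)but-3-yn-1-yl]oxy}silane F4. Desilylation with Bu4NF in THF then returns alcohol 5. The fallback sets out from 3 and comes back to the route at 5.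

**Further compounds**

F0 | step 9 | none | none
F0 | step 8 | none | none
F1 | step 2 | (1S,2S)-2-methyl-1-(3,4,5-trimethoxyphenyl)but-3-en-1-ol | O[C@H](c1cc(OC)c(OC)c(OC)c1)[C@@H](C)C=C
F2 | step 2 | tert-butyldimethyl{[(1S,2S)-2-methyl-1-(3,4,5-trimethoxyphenyl)but-3-en-1-yl]oxy}silane | CC(C)(C)[Si](C)(C)O[C@H](c1cc(OC)c(OC)c(OC)c1)[C@@H](C)C=C
F3 | step 2 | (2R,3S)-3-(tert-butyldimethylsilyloxy)-2-methyl-3-(3,4,5-trimethoxyphenyl)propanal | CC(C)(C)[Si](C)(C)O[C@H](c1cc(OC)c(OC)c(OC)c1)[C@@H](C)C=O
F4 | step 2 | tert-butyldimethyl{[(1S,2S)-2-methyl-1-(3,4,5-trimethoxyphenyl)but-3-yn-1-yl]oxy}silane | CC(C)(C)[Si](C)(C)O[C@H](c1cc(OC)c(OC)c(OC)c1)[C@@H](C)C#C
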